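No rate constant of this flask is given, so the first question is what constant the runs themselves yield.

the same everywhere: starting material 1.1 M

| flask | reagent in the second phase | remark | time | volume of the second phase over the first |
|---|---|---|---|---|
| Friday's | 2.8 M | run made earlier |  |  |
| Sunday's | 4.4 M | run made earlier |  |  |
| flask | 1.98 M |  | 8.0 h | 2.0 |

- Friday's (time / h: target / %): 0.833: 0; 2.50: 2; 4.00: 6; 6.00: 7; 10.0: 14
- Sunday's (time / h: target / %): 0.833: 1; 2.50: 1; 4.00: 6; 6.00: 12; 10.0: 12

(each reading ± 1.5 percentage points)

- in the second phase: reagent in the second phase; everything else is in the first
- charges count per volume of the first phase; a concentration in a rate is the amount of a species over the volume of its own phase; every rate counts per litre of the first phase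
- the numbers in the tables scatter by 1.5 percentage points (one standard deviation)
- the earlier runs hold the two phases in the same ratio of volumes as the flask asked about

- east: doubling the transfer coefficient of the reagent in the second phase, all else as stated
- west: doubling the amount of reagent in the second phase, all else as stated

* amount of target at 8.0 h, in percent of the starting material charged
* the change that raises the amount of target at 8.0 h, in percent of the starting material charged most ("none" if none brings more than 2 percentage points) (east / west / none)
* amount of target at 8.0 h, in percent of the starting material charged, after east

**Which number do you take from these runs?** Friday's readings sum to 29.0 % of the charge, and Sunday's to 32.0 %. Both were read at the same times, so their ratio compares the two charges over one set of times. Time cancels from it where the two curves have one shape; these readings are too scattered to show that, so I read the ratio as an average that leans on the late, larger readings. The logarithm of that ratio over the logarithm of the ratio of reagent charges gives 0.218: the charge exponent, how steeply target follows the reagent charged over these times, an apparent reaction order.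

**How firm is it?** Not very: the scatter of the sums puts 0.345 on it either way.

**And the flask?** The readings at 6.00 h and 10.0 h, on either side of the asked time, average 11.2 %. Scaled by the exponent from the middle of the two charges down to the flask's, that gives 9.93 %.

**Does west clear the mark?** Doubling the charge multiplies target by two raised to the exponent, a gain of 1.6 percentage points, which is under 2 points. But clearing the mark takes an exponent of 0.265, well inside the band, so I commit to west, narrowly.

**Why not east?** If transfer is first order, both changes double the inflow at the start, but the coefficient then hastens the same filling, while the charge also raises where it ends. I therefore put east's gain below west's, and target after east between 9.93 % and 11.5 %.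

The forecast gave 10 %, none and 10.5 % after east, reasoning “so transfer is probably not limiting”.

The simulated flask gives 8.43 %. West adds 3.9 points and east 1.7 points, which makes 10.1 % after east, so the answer is west.

    starting material + reagent in the reaction phase → target (k = 6.10 × 10⁻⁴ M⁻¹ min⁻¹)
    reagent in the reaction phase ⇌ reagent in the second phase, rate k2*([reagent in the reaction phase] - [reagent in the second phase]/K2) per volume of the first phase (partition coefficient = 0.640, kL = 0.00220 min⁻¹)
    target → over-reaction product (k = 3.90 × 10⁻⁴ min⁻¹)
    reagent in the reaction phase + target → over-reacted product (k = 0.00270 M⁻¹ min⁻¹)

The resistance to transfer is one part of this ranking: in the flask without it, target reaches 11.7 % instead of 8.43 %, and the best change turns. West's gain gives this flask a charge exponent of 0.545. Carried to Friday's run at its last reading, 11.9 %, with the reagent charge cut to the flask's, that exponent gives 9.87 %, and the simulated run with that one change gives 10.1 %.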